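The earlier runs and the new flask stem from a simulated flask from invented constants; scatter was added.

The first product in amber is close to its last reading at its first sample: it reads 46.2% at 1.50 min and 48.3% at 20.0 min.

common to all: substrate 0.20 mM
- teal: reagent 0.13 mM; run made earlier
- ochre: reagent 0.38 mM; run made earlier
- amber: reagent 0.93 mM; run made earlier
- noon: reagent 0.800 mM; time 25 min
- winter: reagent 0.200 mM; time 25 min
- dawn: reagent 0.160 mM; time 25 min

- teal (time / min: double product / %, first product / %): 1.33: 0, 23.6; 2.50: 0, 23.9; 5.00: 0.7, 24.4; 10.0: 0.6, 24.9; 20.0: 1.2, 26.2
- ochre (time / min: double product / %, first product / %): 4.00: 1.6, 38.9; 8.00: 0.9, 40.3; 10.0: 0, 40.9; 15.0: 1.6, 38.2; 20.0: 2.3, 40.7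
- amber (time / min: double product / %, first product / %): 1.50: 2.0, 46.2; 4.00: 1.6, 48.7; 8.00: 2.3, 47.9; 12.0: 2.2, 48.2; 20.0: 3.2, 48.3

(readings scatter by 1 percentage point)

- the numbers in the tables scatter by 1 percentage point (one standard deviation)
- steps thought possible: reagent + first product -> over-reaction product; reagent + other mono adduct -> double product + by-product; substrate + reagent -> first product + by-product; 2 reagent -> self-condensation product; reagent + first product -> double product + by-product; substrate + reagent -> other mono adduct + by-product

1. which of these holds the largest part of the substrate at the end of noon (substrate / double product / first product / other mono adduct)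
2. which of these holds the largest part of the substrate at the end of winter (substrate / double product / first product / other mono adduct)
3. which of these holds the largest part of the substrate at the end of dawn (substrate / double product / first product / other mono adduct)
4. double product at the end of noon, in percent of the substrate charged

We climb the ladder from the fastest rung. Within the first minutes, the reagent attacks the substrate and, we take it, condenses with itself. Next comes the plateau, so we read the end of each flask at 25 min as its plateau. On that plateau the double product of amber averages 2.26%. Noon is charged with less reagent than amber, so we commit to about that figure or a little less.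

Attack on the substrate and self-condensation are both bimolecular, so we assume the percentages follow the equivalents e = c(reagent)/c(substrate) as charged. We try a saturating curve:

M(e) = C · e / (e + H)

Here C is the ceiling and H is the half-charge, the equivalents at which the first product reaches half of its ceiling. Teal gives 24.6% at e = 0.650, and amber gives 47.9% at e = 4.65. As readings, these yield:

C = 56.5%, H = 0.844

Ochre, left out of this, is predicted at 39.2% and averages 39.8%.

The zero of our scale is the even split, where the ceiling C is half of the substrate. Our C stands above that, so we read C as the first product's share of the substrate consumed, and substrate left is 1 − M/C. Winter then has M = 30.7% and substrate left 45.8%, more than its first product. Dawn has M = 27.5% and substrate left 51.3%, more than its first product. Noon has M = 46.7%, with substrate left 17.4% and other mono adduct 35.9%, each less than its first product.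

The forecast names first product, substrate and substrate for noon, winter and dawn, with 2.6% double product at noon, above our figure, and it starts from this: “The first product reaches its plateau before the first sample”.

Noon gives first product as largest, at 47.2%, with 25.3% substrate and 1.93% double product. Winter gives substrate at 53.0%, and dawn gives substrate at 58.0%.

    reagent + first product → over-reaction product (k = 4.90 M⁻¹ s⁻¹)
    reagent + other mono adduct → double product + by-product (k = 11.0 M⁻¹ s⁻¹)
    substrate + reagent → first product + by-product (k = 230 M⁻¹ s⁻¹)
    2 reagent → self-condensation product (k = 400 M⁻¹ s⁻¹)
    reagent + first product → double product + by-product (k = 11.0 M⁻¹ s⁻¹)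
    substrate + reagent → other mono adduct + by-product (k = 120 M⁻¹ s⁻¹)

Noon's first product lands near our 46.7%, but its substrate stands above our 17.4%. In noon the reagent is the limiting reagent, with 0% of its charge left at 25.0 min. The neighbour keeps noon's reagent but holds 0.80 mM of substrate, so e = 1.00. The half-charge gives it 30.6% first product, and the flask gives 30.4%, with substrate largest at 53.0%.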